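**Plan**
- The retrosynthesis first cuts the aryl–C1' bond (quinone taken back to a hydroquinone dimethyl ether and an allylic chloride). It then cuts C9'–C10', and finally the C8'–C9' two-carbon extension that grows from the E methyl group of geraniol.
- The structural feature that allows the central cut: C9' is a secondary carbinol bonded directly to alkene carbon C10'. Such an allylic alcohol is the oxidation product of a secondary allylic boronic ester, whereas a carbonyl addition at C9' would need a β,γ-unsaturated aldehyde that slips into conjugation.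
- Forward: geraniol is turned into the C1'–C9' homoallylic carbamate (six steps) and 6-methylhept-5-en-2-one into the C10'–C16' (E)-alkenyl pinacol boronate (three steps).
- The two are joined at C9'–C10' by lithiation–borylation–oxidation. Desilylation, chlorination at C1', copper-catalysed arylation and oxidation to the quinone follow. No ring is formed; the only ring is the purchased arene.
- Stereochemistry: C9' (S) comes from (+)-sparteine-directed deprotonation, 2'E from geraniol, 6'E from SeO2 attack on the E methyl group, and 10'E from syn methylalumination.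

Key step: step 10

Remark: the side chain is numbered from the ring-bound CH2 (C1') to the terminal C(CH3)2 carbon (C15'), and (+)-sparteine is taken to be purchasable.

**Route**

Step 1
Reactants: 1 geraniol
Product: 2 geranyl tert-butyldiphenylsilyl ether
Conditions: TBDPSCl, imidazole, CH2Cl2, 0 °C → rt
Reagents that add atoms: tert-butyl(chloro)diphenylsilane, CC(C)(C)[Si](Cl)(c1ccccc1)c1ccccc1
Why: Imidazole-promoted silylation of a primary allylic alcohol is routine, and the bulky silyl ether should last through every later step until fluoride is applied.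

Step 2
Reactants: 2 geranyl tert-butyldiphenylsilyl ether
Product: 3 (2E,6E)-8-[tert-butyl(diphenyl)silyl]oxy-2,6-dimethylocta-2,6-dien-1-ol
Conditions: SeO2 (cat.), t-BuOOH, salicylic acid (cat.), CH2Cl2, rt
Reagents that add atoms: tert-butyl hydroperoxide, CC(C)(C)OO (terminal oxygen source); selenium dioxide, O=[Se]=O (transfers the oxygen)
Why: The Sharpless SeO2/t-BuOOH allylic oxidation (ene reaction, then 2,3-sigmatropic shift) should attack the more electron-rich terminal alkene at its E methyl group; any enal 4 formed alongside is carried on because step 3 converges on it.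

Step 3
Reactants: 3 (2E,6E)-8-[tert-butyl(diphenyl)silyl]oxy-2,6-dimethylocta-2,6-dien-1-ol
Product: 4 (2E,6E)-8-[tert-butyl(diphenyl)silyl]oxy-2,6-dimethylocta-2,6-dienal
Conditions: MnO2, CH2Cl2, rt
Reagents that add atoms: none
Why: MnO2 oxidation of an allylic alcohol should stop at the enal without touching the silyl ether or the alkene geometry.

Step 4
Reactants: 4 (2E,6E)-8-[tert-butyl(diphenyl)silyl]oxy-2,6-dimethylocta-2,6-dienal
Product: 5 tert-butyl{[(2E,6E)-3,7-dimethylnona-2,6,8-trien-1-yl]oxy}diphenylsilane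
Conditions: Ph3PCH3Br, KOt-Bu, THF, 0 °C → rt
Reagents that add atoms: methyltriphenylphosphonium bromide, [Br-].C[P+](c1ccccc1)(c1ccccc1)c1ccccc1
Why: Wittig methylenation of the enal should give the terminal 1,3-diene and leave the existing E alkenes unchanged.

Step 5
Reactants: 5 tert-butyl{[(2E,6E)-3,7-dimethylnona-2,6,8-trien-1-yl]oxy}diphenylsilane
Product: 7 (3E,7E)-9-[tert-butyl(diphenyl)silyl]oxy-3,7-dimethylnona-3,7-dien-1-ol, via alkylborane 6 (not isolated)
Conditions: 9-BBN, THF, 0 °C → rt; then NaOH aq, H2O2, 0 °C → rt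
Reagents that add atoms: hydrogen peroxide, OO
Why: Brown hydroboration with the bulky 9-BBN should select the monosubstituted terminal alkene over the three trisubstituted ones and place boron on the terminal carbon, so oxidation gives the homoallylic primary alcohol with C9' in place.

Step 6
Reactants: 7 (3E,7E)-9-[tert-butyl(diphenyl)silyl]oxy-3,7-dimethylnona-3,7-dien-1-ol
Product: 8 (3E,7E)-9-[tert-butyl(diphenyl)silyl]oxy-3,7-dimethylnona-3,7-dien-1-yl N,N-diisopropylcarbamate
Conditions: i-Pr2NCOCl, Et3N, CH2Cl2, reflux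
Reagents that add atoms: N,N-diisopropylcarbamoyl chloride, CC(C)N(C(C)C)C(Cl)=O
Why: O-Acylation of the primary alcohol with the carbamoyl chloride should install the Hoppe carbamate that later directs and stabilises lithiation at C9'.

Step 7
Reactants: 9 6-methylhept-5-en-2-one
Product: 11 6-methylhept-5-en-1-yne, via enol phosphate 10 (not isolated)
Conditions: LiN(i-Pr)2, THF, −78 °C; ClP(O)(OEt)2, −78 °C → rt; then LiN(i-Pr)2 (2.3 equiv), −78 °C → rt; H2O
Reagents that add atoms: none
Why: The Negishi one-flask conversion of a methyl ketone into a terminal alkyne relies on kinetic enolisation at the methyl group, O-phosphorylation and base-induced elimination of diethyl phosphate, and the trisubstituted alkene is a spectator.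

Step 8
Reactants: 11 6-methylhept-5-en-1-yne
Product: 13 (1E)-1-iodo-2,6-dimethylhepta-1,5-diene, via alkenylalane 12 (not isolated)
Conditions: AlMe3, Cp2ZrCl2 (0.25 equiv), CH2Cl2, 0 °C → rt; then I2, THF, −30 → 0 °C
Reagents that add atoms: trimethylaluminium, C[Al](C)C; iodine, II
Why: Negishi zirconium-catalysed methylalumination adds methyl and aluminium syn across the alkyne with aluminium at the terminus, and iodinolysis with retention should fix the E trisubstituted alkenyl iodide.

Step 9
Reactants: 13 (1E)-1-iodo-2,6-dimethylhepta-1,5-diene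
Product: 15 2-[(1E)-2,6-dimethylhepta-1,5-dien-1-yl]-4,4,5,5-tetramethyl-1,3,2-dioxaborolane, via alkenyllithium 14 (not isolated)
Conditions: t-BuLi (2.1 equiv), Et2O, −78 °C; i-PrOBpin, −78 °C → rt
Reagents that add atoms: 2-isopropoxy-4,4,5,5-tetramethyl-1,3,2-dioxaborolane, CC(C)OB1OC(C)(C)C(C)(C)O1
Why: Lithium–iodine exchange proceeds with retention of alkene geometry, and borylation of the alkenyllithium with the isopropoxy boronate should give the E alkenyl pinacol boronate.

Step 10
Reactants: 8 (3E,7E)-9-[tert-butyl(diphenyl)silyl]oxy-3,7-dimethylnona-3,7-dien-1-yl N,N-diisopropylcarbamate; 15 2-[(1E)-2,6-dimethylhepta-1,5-dien-1-yl]-4,4,5,5-tetramethyl-1,3,2-dioxaborolane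
Product: 19 (2E,6E,9S,10E)-1-[tert-butyl(diphenyl)silyl]oxy-3,7,11,15-tetramethylhexadeca-2,6,10,14-tetraen-9-ol, via lithiated carbamate 16 (not isolated), via boronate complex 17 (not isolated), via allylic boronic ester 18 (not isolated)
Conditions: s-BuLi (1.3 equiv), (+)-sparteine (1.3 equiv), Et2O, −78 °C, 5 h; 15 (1.5 equiv), −78 °C, 1 h; MgBr2·OEt2, −78 °C → reflux; then NaOH aq, H2O2, THF, 0 °C → rt
Reagents that add atoms: hydrogen peroxide, OO
Why: The s-BuLi·(+)-sparteine complex should remove the pro-R hydrogen of the OCH2 group to give the configurationally stable, carbonyl-chelated (R)-α-lithio carbamate 16, which adds to the boron of 15 with retention to form boronate complex 17. In 17 the alkenyl group shifts from boron to C9' antiperiplanar to the departing carbamate (inversion at carbon, assisted by MgBr2) to give (S)-allylic boronic ester 18, and alkaline H2O2 replaces boron by hydroxyl with retention. The closest known reaction type is the Hoppe-type lithiation–borylation of primary alkyl carbamates with alkenyl pinacol boronates, a Matteson-type 1,2-metallate rearrangement followed by oxidation, which unites two nucleophilic carbons through boron. No ring is closed, and the single new stereocentre C9' is controlled by the diamine, the sequence retention, inversion, retention turning (R)-16 into the (S)-carbinol. The step needs deprotonation at C9' and not at the allylic C8' or C1' positions, which the carbamate carbonyl secures by directing the base to its own α-hydrogens at −78 °C in Et2O. The migrating alkenyl group keeps its E geometry, and the γ,γ-disubstituted allylic pinacol boronate should resist 1,3-boron shift before oxidation.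

Step 11
Reactants: 19 (2E,6E,9S,10E)-1-[tert-butyl(diphenyl)silyl]oxy-3,7,11,15-tetramethylhexadeca-2,6,10,14-tetraen-9-ol
Product: 20 (2E,6E,9S,10E)-3,7,11,15-tetramethylhexadeca-2,6,10,14-tetraene-1,9-diol
Conditions: Bu4NF, THF, 0 °C → rt
Reagents that add atoms: none
Why: Fluoride-mediated desilylation, driven by the strong silicon–fluorine bond, should free the primary allylic alcohol without affecting the C9' carbinol or the alkenes.

Step 12
Reactants: 20 (2E,6E,9S,10E)-3,7,11,15-tetramethylhexadeca-2,6,10,14-tetraene-1,9-diol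
Product: 22 (2E,6E,9S,10E)-1-chloro-3,7,11,15-tetramethylhexadeca-2,6,10,14-tetraen-9-ol, via primary mesylate 21 (not isolated)
Conditions: MsCl (1.05 equiv), LiCl, 2,4,6-collidine, DMF, 0 °C
Reagents that add atoms: lithium chloride, [Li+].[Cl-]; methanesulfonyl chloride, CS(=O)(=O)Cl (its chloride joins the same chloride pool)
Why: In the Collington–Meyers chlorination the unhindered primary allylic hydroxyl is mesylated much faster than the hindered secondary one, and chloride displaces the mesylate in an SN2 sense without allylic transposition, so C9' is left alone.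

Step 13
Reactants: 23 4-methoxy-2-methylphenol
Product: 24 2-bromo-4-methoxy-6-methylphenol
Conditions: NBS, CH2Cl2, 0 °C
Reagents that add atoms: N-bromosuccinimide, O=C1CCC(=O)N1Br
Why: Electrophilic aromatic bromination should go ortho to the free hydroxyl, the strongest activating group, because its para position is blocked by methoxy.

Step 14
Reactants: 24 2-bromo-4-methoxy-6-methylphenol
Product: 25 1-bromo-2,5-dimethoxy-3-methylbenzene
Conditions: MeI, K2CO3, acetone, reflux
Reagents that add atoms: iodomethane, CI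
Why: Williamson O-methylation of the phenoxide should give the hydroquinone dimethyl ether, which tolerates the organometallic coupling.

Step 15
Reactants: 22 (2E,6E,9S,10E)-1-chloro-3,7,11,15-tetramethylhexadeca-2,6,10,14-tetraen-9-ol; 25 1-bromo-2,5-dimethoxy-3-methylbenzene
Product: 27 (2E,6E,9S,10E)-1-(2,5-dimethoxy-3-methylphenyl)-3,7,11,15-tetramethylhexadeca-2,6,10,14-tetraen-9-ol, via arylmagnesium bromide 26 (not isolated)
Conditions: 25, Mg, THF, reflux (gives 26, 3 equiv); then 22, CuI (10 mol%), THF, −30 → 0 °C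
Reagents that add atoms: none
Why: In this copper-catalysed SN2 allylic substitution by an aryl Grignard reagent, one equivalent of 26 is consumed by the C9' hydroxyl to give an inert alkoxide, and the aryl group should attack the unhindered primary carbon because γ attack would build a quaternary centre, so the 2'E geometry is kept.

Step 16
Reactants: 27 (2E,6E,9S,10E)-1-(2,5-dimethoxy-3-methylphenyl)-3,7,11,15-tetramethylhexadeca-2,6,10,14-tetraen-9-ol
Product: 28 2-[(2E,6E,9S,10E)-9-hydroxy-3,7,11,15-tetramethylhexadeca-2,6,10,14-tetraen-1-yl]-6-methylcyclohexa-2,5-diene-1,4-dione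
Conditions: (NH4)2Ce(NO3)6 (2.5 equiv), MeCN/H2O, 0 °C, short reaction time
Reagents that add atoms: water, O
Why: Oxidative demethylation of the 1,4-dimethoxyarene by tetravalent cerium (two one-electron oxidations, ipso attack of water, loss of methanol) should give the 1,4-benzoquinone, and the brief exposure at 0 °C is meant to spare the allylic carbinol and the trisubstituted alkenes.

**Compound list**

1 | geraniol, (2E)-3,7-dimethylocta-2,6-dien-1-ol | CC(C)=CCC/C(C)=C/CO | starting material
2 | geranyl tert-butyldiphenylsilyl ether | CC(C)=CCC/C(C)=C/CO[Si](c1ccccc1)(c1ccccc1)C(C)(C)C | intermediate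
3 | (2E,6E)-8-[tert-butyl(diphenyl)silyl]oxy-2,6-dimethylocta-2,6-dien-1-ol | OC/C(C)=C/CC/C(C)=C/CO[Si](c1ccccc1)(c1ccccc1)C(C)(C)C | intermediate
4 | (2E,6E)-8-[tert-butyl(diphenyl)silyl]oxy-2,6-dimethylocta-2,6-dienal | O=C/C(C)=C/CC/C(C)=C/CO[Si](c1ccccc1)(c1ccccc1)C(C)(C)C | intermediate
5 | tert-butyl{[(2E,6E)-3,7-dimethylnona-2,6,8-trien-1-yl]oxy}diphenylsilane | C=C/C(C)=C/CC/C(C)=C/CO[Si](c1ccccc1)(c1ccccc1)C(C)(C)C | intermediate
6 | 9-[(3E,7E)-9-[tert-butyl(diphenyl)silyl]oxy-3,7-dimethylnona-3,7-dien-1-yl]-9-borabicyclo[3.3.1]nonane (alkylborane, formed in the flask) | C1CCC2CCCC1B2CC/C(C)=C/CC/C(C)=C/CO[Si](c1ccccc1)(c1ccccc1)C(C)(C)C | intermediate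
7 | (3E,7E)-9-[tert-butyl(diphenyl)silyl]oxy-3,7-dimethylnona-3,7-dien-1-ol | OCC/C(C)=C/CC/C(C)=C/CO[Si](c1ccccc1)(c1ccccc1)C(C)(C)C | intermediate
8 | (3E,7E)-9-[tert-butyl(diphenyl)silyl]oxy-3,7-dimethylnona-3,7-dien-1-yl N,N-diisopropylcarbamate | CC(C)N(C(C)C)C(=O)OCC/C(C)=C/CC/C(C)=C/CO[Si](c1ccccc1)(c1ccccc1)C(C)(C)C | intermediate
9 | 6-methylhept-5-en-2-one | CC(=O)CCC=C(C)C | starting material
10 | diethyl 6-methylhepta-1,5-dien-2-yl phosphate (enol phosphate, formed in the flask) | C=C(CCC=C(C)C)OP(=O)(OCC)OCC | intermediate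
11 | 6-methylhept-5-en-1-yne | CC(C)=CCCC#C | intermediate
12 | [(1E)-2,6-dimethylhepta-1,5-dien-1-yl]dimethylalane (formed in the flask) | CC(C)=CCC/C(C)=C/[Al](C)C | intermediate
13 | (1E)-1-iodo-2,6-dimethylhepta-1,5-diene | CC(C)=CCC/C(C)=C/I | intermediate
14 | [(1E)-2,6-dimethylhepta-1,5-dien-1-yl]lithium (formed in the flask) | CC(C)=CCC/C(C)=C/[Li] | intermediate
15 | 2-[(1E)-2,6-dimethylhepta-1,5-dien-1-yl]-4,4,5,5-tetramethyl-1,3,2-dioxaborolane | CC(C)=CCC/C(C)=C/B1OC(C)(C)C(C)(C)O1 | intermediate
16 | (R)-α-lithio derivative of carbamate 8, lithium at C9' (formed in the flask) | [Li][C@@H](OC(=O)N(C(C)C)C(C)C)C/C(C)=C/CC/C(C)=C/CO[Si](c1ccccc1)(c1ccccc1)C(C)(C)C | intermediate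
17 | lithium boronate complex of 16 and 15, (R) at C9' (formed in the flask) | [Li+].CC(C)=CCC/C(C)=C/[B-]1(OC(C)(C)C(C)(C)O1)[C@@H](OC(=O)N(C(C)C)C(C)C)C/C(C)=C/CC/C(C)=C/CO[Si](c1ccccc1)(c1ccccc1)C(C)(C)C | intermediate
18 | (S)-C9' allylic pinacol boronic ester of the C1'–C16' chain, C1' O-TBDPS (formed in the flask) | CC(C)=CCC/C(C)=C/[C@@H](B1OC(C)(C)C(C)(C)O1)C/C(C)=C/CC/C(C)=C/CO[Si](c1ccccc1)(c1ccccc1)C(C)(C)C | intermediate
19 | (2E,6E,9S,10E)-1-[tert-butyl(diphenyl)silyl]oxy-3,7,11,15-tetramethylhexadeca-2,6,10,14-tetraen-9-ol | CC(C)=CCC/C(C)=C/[C@@H](O)C/C(C)=C/CC/C(C)=C/CO[Si](c1ccccc1)(c1ccccc1)C(C)(C)C | intermediate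
20 | (2E,6E,9S,10E)-3,7,11,15-tetramethylhexadeca-2,6,10,14-tetraene-1,9-diol | CC(C)=CCC/C(C)=C/[C@@H](O)C/C(C)=C/CC/C(C)=C/CO | intermediate
21 | (2E,6E,9S,10E)-9-hydroxy-3,7,11,15-tetramethylhexadeca-2,6,10,14-tetraen-1-yl methanesulfonate (formed in the flask) | CC(C)=CCC/C(C)=C/[C@@H](O)C/C(C)=C/CC/C(C)=C/COS(C)(=O)=O | intermediate
22 | (2E,6E,9S,10E)-1-chloro-3,7,11,15-tetramethylhexadeca-2,6,10,14-tetraen-9-ol | CC(C)=CCC/C(C)=C/[C@@H](O)C/C(C)=C/CC/C(C)=C/CCl | intermediate
23 | 4-methoxy-2-methylphenol | COc1ccc(O)c(C)c1 | starting material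
24 | 2-bromo-4-methoxy-6-methylphenol | COc1cc(C)c(O)c(Br)c1 | intermediate
25 | 1-bromo-2,5-dimethoxy-3-methylbenzene | COc1cc(C)c(OC)c(Br)c1 | intermediate
26 | (2,5-dimethoxy-3-methylphenyl)magnesium bromide (formed in the flask) | COc1cc(C)c(OC)c([Mg]Br)c1 | intermediate
27 | (2E,6E,9S,10E)-1-(2,5-dimethoxy-3-methylphenyl)-3,7,11,15-tetramethylhexadeca-2,6,10,14-tetraen-9-ol | CC(C)=CCC/C(C)=C/[C@@H](O)C/C(C)=C/CC/C(C)=C/Cc1cc(OC)cc(C)c1OC | intermediate
28 | 2-[(2E,6E,9S,10E)-9-hydroxy-3,7,11,15-tetramethylhexadeca-2,6,10,14-tetraen-1-yl]-6-methylcyclohexa-2,5-diene-1,4-dione | CC(C)=CCC/C(C)=C/[C@@H](O)C/C(C)=C/CC/C(C)=C/CC1=CC(=O)C=C(C)C1=O | target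

**Count**

Total steps: 16. Longest linear sequence: 11 steps (steps 1–6, 10, 11, 12, 15, 16); the boronate (steps 7–9) and the aryl bromide (steps 13, 14) are side branches.

**Steps most likely to fail**

Step 10. Lithiation may be diverted to the allylic C–H bonds, or the alkenyl shift in the carbamate-derived boronate complex may be so slow that prolonged heating with MgBr2 erodes the allylic boronate. The fallback changes the carbenoid precursor. Setting out from 7, Mitsunobu esterification with 2,4,6-triisopropylbenzoic acid (PPh3, DIAD, THF) should give the 2,4,6-triisopropylbenzoate F1. Treatment with s-BuLi and (+)-sparteine in Et2O at −78 °C should give the (R)-α-lithio benzoate F2, which is trapped by 15 as the boronate complex F3. The better leaving group should let the alkenyl shift proceed on warming to room temperature without a Lewis acid, giving 18, and oxidation as before comes back to the route at 19.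

Step 15. The free hydroxyl may quench the aryl nucleophile, the aryl group may be delivered to the γ carbon, or the aryl Grignard reagent may form poorly. The fallback makes the bond with palladium instead of copper. Setting out from 25, Miyaura borylation (B2pin2, PdCl2(dppf), KOAc, dioxane, 80 °C) should give the aryl pinacol boronate F4. Suzuki–Miyaura allyl–aryl coupling of F4 with chloride 22 (Pd(PPh3)4, K2CO3, THF/H2O, 60 °C) tolerates the free carbinol, should deliver the aryl group to the less hindered allyl terminus, and comes back to the route at 27.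

Step 16. The unprotected allylic carbinol may be oxidised or ionised with allylic transposition under the acidic cerium oxidation. The fallback masks it during the oxidation. Setting out from 27, silylation (TBSCl, imidazole, DMF) should give the tert-butyldimethylsilyl ether F5. Oxidation with (NH4)2Ce(NO3)6 in MeCN/H2O at 0 °C should give the silyl-protected quinone F6, and HF·pyridine buffered with pyridine in THF at 0 °C should release 28.

**Further compounds**

F1 | step 10 | (3E,7E)-9-[tert-butyl(diphenyl)silyl]oxy-3,7-dimethylnona-3,7-dien-1-yl 2,4,6-triisopropylbenzoate | CC(C)c1cc(C(C)C)c(C(=O)OCC/C(C)=C/CC/C(C)=C/CO[Si](c2ccccc2)(c2ccccc2)C(C)(C)C)c(C(C)C)c1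
F2 | step 10 | (R)-α-lithio derivative of benzoate F1, lithium at C9' | [Li][C@@H](OC(=O)c1c(C(C)C)cc(C(C)C)cc1C(C)C)C/C(C)=C/CC/C(C)=C/CO[Si](c1ccccc1)(c1ccccc1)C(C)(C)C
F3 | step 10 | lithium boronate complex of F2 and 15, (R) at C9' | [Li+].CC(C)=CCC/C(C)=C/[B-]1(OC(C)(C)C(C)(C)O1)[C@@H](OC(=O)c1c(C(C)C)cc(C(C)C)cc1C(C)C)C/C(C)=C/CC/C(C)=C/CO[Si](c1ccccc1)(c1ccccc1)C(C)(C)C
F4 | step 15 | 2-(2,5-dimethoxy-3-methylphenyl)-4,4,5,5-tetramethyl-1,3,2-dioxaborolane | COc1cc(C)c(OC)c(B2OC(C)(C)C(C)(C)O2)c1
F5 | step 16 | tert-butyldimethylsilyl ether of 27 at the C9' oxygen | CC(C)=CCC/C(C)=C/[C@@H](O[Si](C)(C)C(C)(C)C)C/C(C)=C/CC/C(C)=C/Cc1cc(OC)cc(C)c1OC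
F6 | step 16 | tert-butyldimethylsilyl ether of 28 at the C9' oxygen | CC(C)=CCC/C(C)=C/[C@@H](O[Si](C)(C)C(C)(C)C)C/C(C)=C/CC/C(C)=C/CC1=CC(=O)C=C(C)C1=O
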